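## Retrosynthetic overview

1. The target is the anti, head-to-head [2+2] dimer of two (E)-3-(1-oxybutyl)-4-bromo-5-(bromomethylene)butenolides. The ring bromines are trans to each other and each is trans to the lactone O on the neighbouring spiro carbon. The side chains are 1'S and 1'R, so a C2-symmetric (1'R,1'R)-diol dimer is made, one carbinol is inverted (Mitsunobu, AcOH) and the other acetylated.
2. Cyclobutane (last ring): intramolecular photochemical [2+2] of a bis-butenolide whose two (R)-carbinol oxygens are clamped by an iPr2Si–O–SiiPr2 bridge. This step sets all four ring stereocentres.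
3. Both butenolide rings (formed together, before the cyclobutane): 5-exo-dig bromolactonisation of (2E)-3-bromopent-2-en-4-ynoic acids, which gives the (E)-bromomethylene.
4. Bromo-enyne acids: Claisen acylation of the silyl-bridged β-silyloxy ester with TMS-propynoyl chloride, then enol → vinyl bromide.
5. All chirality comes from methyl (R)-3-hydroxyhexanoate.

Assumption: methyl (R)-3-hydroxyhexanoate (the methanolysis monomer of bacterial polyhydroxyalkanoate, also two steps from bulk (S)-4-chloro-3-hydroxybutanoate esters) and 3-(trimethylsilyl)prop-2-ynoyl chloride are taken as purchasable.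

## Route

Step 1
Reactants: 1 methyl (R)-3-hydroxyhexanoate (2 equiv)
Product: 2 dimethyl (3R,3'R)-3,3'-[(1,1,3,3-tetraisopropyldisiloxane-1,3-diyl)bis(oxy)]dihexanoate
Conditions: iPr2Si(Cl)OSi(Cl)iPr2 (0.5 equiv), imidazole, DMAP (cat.), DMF, 0 °C to rt
Reagents that add atoms: 1,3-dichloro-1,1,3,3-tetraisopropyldisiloxane CC(C)[Si](Cl)(C(C)C)O[Si](Cl)(C(C)C)C(C)C
Why: Two-fold O-silylation (silyl ether formation) joins two molecules of 1 through a disiloxane bridge that protects both carbinols and later acts as the photochemical clamp; the bought stereocentre is not touched.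

Step 2
Reactants: 2 the bridged diester; 3 3-(trimethylsilyl)prop-2-ynoyl chloride (2.2 equiv)
Product: 4 bridged bis(β-keto ester): each ester α-carbon of 2 carries a 3-(trimethylsilyl)prop-2-ynoyl group (α-epimer mixture, carbinols R,R)
Conditions: LiHMDS (4.4 equiv), THF, −78 °C; then 3, −78 °C; aq NH4Cl
Reagents that add atoms: none
Why: Crossed Claisen C-acylation of the ester lithium enolates by the acid chloride (the second equivalent of base parks each product as its enolate); the new α-centres are unimportant because they become sp2 in step 3.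

Step 3
Reactants: 4 the bis(β-keto ester)
Product: 6 bridged bis[methyl (2E)-3-bromo-2-((1R)-1-silyloxybutyl)pent-2-en-4-ynoate] with terminal alkynes and CO2Me cis to the alkyne, via bis(silylalkynyl bromoenoate) 5 (not isolated)
Conditions: Ph3P·Br2 (2.4 equiv), Et3N, MeCN, 0 °C; then K2CO3 (cat.), MeOH, 0 °C, 20 min
Reagents that add atoms: dibromotriphenylphosphorane BrP(Br)(c1ccccc1)(c1ccccc1)c1ccccc1
Why: Enol deoxybromination (vinylogous Appel-type): under amine-only, non-chelating conditions the enolate oxygen is phosphonylated trans to the ester and bromide replaces it by addition–elimination with retention, so Br ends trans to CO2Me, after which base methanolysis of the C(sp)–Si bonds frees the alkynes.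

Step 4
Reactants: 6 the bis(bromo-enyne methyl ester)
Product: 7 bridged bis[(2E)-3-bromo-2-((1R)-1-silyloxybutyl)pent-2-en-4-ynoic acid]
Conditions: Me3SnOH (10 equiv), 1,2-dichloroethane, 70 °C; 1 M HCl work-up
Reagents that add atoms: trimethyltin hydroxide C[Sn](C)(C)O
Why: Neutral ester hydrolysis (acyl–oxygen cleavage by Me3SnOH) frees both acids without addition–elimination at the vinylic bromide and without harming the disiloxane.

Step 5
Reactants: 7 the bis(bromo-enyne acid)
Product: 8 1,3-bis{(1R)-1-[(5E)-4-bromo-5-(bromomethylene)-2-oxo-2,5-dihydrofuran-3-yl]butoxy}-1,1,3,3-tetraisopropyldisiloxane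
Conditions: NBS (2.2 equiv), KHCO3, MeCN–H2O 10:1, 0 °C, dark
Reagents that add atoms: N-bromosuccinimide O=C1CCC(=O)N1Br
Why: 5-exo-dig bromolactonisation of each (Z)-arranged enynoic acid; anti addition of carboxylate O and Br+ across the terminal alkyne puts the exocyclic Br trans to the ring O, i.e. the (E)-bromomethylene.

Step 6
Reactants: 8 the bridged bis[(E)-bromomethylene butenolide]
Product: 9 disiloxane-bridged photodimer: 4,10,11,12-tetrabromo-1,7-dioxadispiro[4.0.4.2]dodeca-3,9-diene-2,8-dione core (5S,6S,11R,12R) whose C3 and C9 (1R)-butyloxy carbons are joined through O–SiiPr2–O–SiiPr2–O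
Conditions: hν (310 nm LED), degassed MeCN (1 mM), −40 °C
Reagents that add atoms: none
Why: Proposed new method: direct (unsensitised) excitation of the folded conformer of 8 should give an intramolecular excimer that closes suprafacially on both (E)-alkenes faster than C=C torsion, because the three-atom Si–O–Si clamp and allylic 1,3-strain against C4–Br (carbinol H in the ring plane, both bridge oxygens between the rings, both propyl groups outside) hold the two butenolides as an antiparallel, dipole-paired stack; this gives the head-to-head anti (C2) cyclobutane with each CHBr bromine trans to the lactone O of its own spiro carbon and with the helicity (spiro S,S; CHBr R,R) fixed by the two bought (R)-carbinols; the closest known reactions are template- or tether-directed [2+2] photodimerisations of cinnamates and coumarins and the head-to-head dimerisation of protoanemonin to anemonin, but a stereoretentive, tether-controlled dimerisation of halo-γ-ylidenebutenolides has not been shown.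

Step 7
Reactants: 9 the bridged photodimer
Product: 10 (5S,6S,11R,12R)-4,10,11,12-tetrabromo-3,9-bis[(1R)-1-hydroxybutyl]-1,7-dioxadispiro[4.0.4.2]dodeca-3,9-diene-2,8-dione
Conditions: HF·pyridine, THF, 0 °C to rt
Reagents that add atoms: none
Why: Fluoride-driven Si–O cleavage (desilylation) removes the clamp; the lactones, C–Br bonds and the cyclobutane are inert to buffered HF.

Step 8
Reactants: 10 the C2-symmetric diol
Product: 11 (1S)-1-{(5S,6S,11R,12R)-4,10,11,12-tetrabromo-9-[(1R)-1-hydroxybutyl]-2,8-dioxo-1,7-dioxadispiro[4.0.4.2]dodeca-3,9-dien-3-yl}butyl acetate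
Conditions: AcOH (1.0 equiv), PPh3, DIAD, toluene, 0 °C; unreacted 10 recovered and recycled
Reagents that add atoms: acetic acid CC(=O)O
Why: Mitsunobu esterification inverts one carbinol by SN2 on its alkoxyphosphonium salt; the two hydroxyls are homotopic, so either one gives the same (1'S)-acetate/(1'R)-alcohol, and the step is statistical.

Step 9
Reactants: 11 the mono-acetate
Product: 12 target: (1S)-1-{(5S,6S,11R,12R)-9-[(1R)-1-acetoxybutyl]-4,10,11,12-tetrabromo-2,8-dioxo-1,7-dioxadispiro[4.0.4.2]dodeca-3,9-dien-3-yl}butyl acetate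
Conditions: Ac2O, Sc(OTf)3 (2 mol %), MeCN, 0 °C
Reagents that add atoms: acetic anhydride CC(=O)OC(C)=O
Why: Lewis-acid-catalysed acetylation of the remaining alcohol with retention; amine-free conditions avoid addition–elimination at the vinylogous acyl bromides.

## Compound list

1 | methyl (R)-3-hydroxyhexanoate | CCC[C@@H](O)CC(=O)OC | starting material
2 | dimethyl (3R,3'R)-3,3'-[(1,1,3,3-tetraisopropyldisiloxane-1,3-diyl)bis(oxy)]dihexanoate | CCC[C@H](CC(=O)OC)O[Si](C(C)C)(C(C)C)O[Si](C(C)C)(C(C)C)O[C@H](CCC)CC(=O)OC | intermediate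
3 | 3-(trimethylsilyl)prop-2-ynoyl chloride | C[Si](C)(C)C#CC(Cl)=O | starting material
4 | bridged bis(β-keto ester), α-epimer mixture | CCC[C@H](C(C(=O)OC)C(=O)C#C[Si](C)(C)C)O[Si](C(C)C)(C(C)C)O[Si](C(C)C)(C(C)C)O[C@H](CCC)C(C(=O)OC)C(=O)C#C[Si](C)(C)C | intermediate
5 | bridged bis[methyl (2E)-3-bromo-5-(trimethylsilyl)pent-2-en-4-ynoate], not isolated | CCC[C@H](/C(C(=O)OC)=C(\Br)C#C[Si](C)(C)C)O[Si](C(C)C)(C(C)C)O[Si](C(C)C)(C(C)C)O[C@H](CCC)/C(C(=O)OC)=C(\Br)C#C[Si](C)(C)C | intermediate
6 | bridged bis[methyl (2E)-3-bromopent-2-en-4-ynoate] | CCC[C@H](/C(C(=O)OC)=C(\Br)C#C)O[Si](C(C)C)(C(C)C)O[Si](C(C)C)(C(C)C)O[C@H](CCC)/C(C(=O)OC)=C(\Br)C#C | intermediate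
7 | bridged bis[(2E)-3-bromopent-2-en-4-ynoic acid] | CCC[C@H](/C(C(=O)O)=C(\Br)C#C)O[Si](C(C)C)(C(C)C)O[Si](C(C)C)(C(C)C)O[C@H](CCC)/C(C(=O)O)=C(\Br)C#C | intermediate
8 | bridged bis[(5E)-4-bromo-5-(bromomethylene)butenolide], carbinols R,R | CCC[C@H](C1=C(Br)/C(=C\Br)OC1=O)O[Si](C(C)C)(C(C)C)O[Si](C(C)C)(C(C)C)O[C@H](CCC)C1=C(Br)/C(=C\Br)OC1=O | intermediate
9 | disiloxane-bridged photodimer (spiro S,S; CHBr R,R; carbinols R,R) | CCC[C@@H](O[Si](C(C)C)(C(C)C)O[Si]3(C(C)C)C(C)C)C1=C(Br)[C@@]2(OC1=O)[C@@H](Br)[C@H](Br)[C@@]21OC(=O)C([C@@H](CCC)O3)=C1Br | intermediate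
10 | (1'R,1'R)-diol dimer | CCC[C@@H](O)C1=C(Br)[C@@]2(OC1=O)[C@@H](Br)[C@H](Br)[C@@]21OC(=O)C([C@@H](CCC)O)=C1Br | intermediate
11 | (1'S)-acetate / (1'R)-alcohol dimer | CCC[C@H](OC(C)=O)C1=C(Br)[C@@]2(OC1=O)[C@@H](Br)[C@H](Br)[C@@]21OC(=O)C([C@@H](CCC)O)=C1Br | intermediate
12 | CNP0266230.1 | CCC[C@H](OC(C)=O)C1=C(Br)[C@@]2(OC1=O)[C@@H](Br)[C@H](Br)[C@@]21OC(=O)C([C@@H](CCC)OC(C)=O)=C1Br | target

## Step count and risks

Total steps: 9. Longest linear sequence: 9 (1 → 12).

The three steps most likely to fail:

The photocycloaddition of step 6 is the new reaction and the main risk. Possible failures are E→Z isomerisation of the bromomethylene groups before ring closure, C–Br photolysis, or a syn or wrong-helicity adduct. The fallback uses known chemistry and gives up the clamp. It sets out from 8: HF·pyridine in THF cleaves the bridge to (5E)-4-bromo-5-(bromomethylene)-3-[(1R)-1-hydroxybutyl]furan-2(5H)-one F1. F1 is then photodimerised without a template (irradiation of a neat crystalline film, or benzophenone-sensitised in concentrated MeCN), the classical head-to-head dimerisation of γ-ylidenebutenolides of the anemonin type. The dimers are separated by HPLC, and the anti (1'R,1'R)-diol re-enters the route at 10.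

The enol bromination of step 3 may give the wrong alkene geometry, and Ph3P·Br2 may attack the silyl ethers. The fallback sets out from 4. Stereodefined enol tosylation (TsCl, N-methylimidazole, Et3N, MeCN; amine-only conditions place the sulfonate trans to the ester) gives the bridged bis[(2E)-enol tosylate] F2. Pd-catalysed Stille-type stannylation (Me3SnSnMe3, Pd2(dba)3, XPhos, LiCl, dioxane, 80 °C; retention) gives the bridged bis(vinylstannane) F3. Bromodestannylation with Br2 in CH2Cl2 at −78 °C (retention) returns to the route at 5, which is desilylated as in step 3.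

The mono-Mitsunobu of step 8 is statistical and may suffer elimination to the butylidene. The fallback sets out from 10. Ms2O (1.0 equiv) with 2,6-lutidine in CH2Cl2 at −40 °C gives the mono-mesylate F4, separable from diol and bis-mesylate. CsOAc with 18-crown-6 in toluene at 50 °C displaces the mesylate by SN2 with inversion and returns to the route at 11.

## Further compounds

F1 | step 6 | (5E)-4-bromo-5-(bromomethylene)-3-[(1R)-1-hydroxybutyl]furan-2(5H)-one | CCC[C@@H](O)C1=C(Br)/C(=C\Br)OC1=O
F2 | step 3 | bridged bis[methyl (2E)-3-(tosyloxy)-5-(trimethylsilyl)pent-2-en-4-ynoate] | CCC[C@H](/C(C(=O)OC)=C(\OS(=O)(=O)c1ccc(C)cc1)C#C[Si](C)(C)C)O[Si](C(C)C)(C(C)C)O[Si](C(C)C)(C(C)C)O[C@H](CCC)/C(C(=O)OC)=C(\OS(=O)(=O)c1ccc(C)cc1)C#C[Si](C)(C)C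
F3 | step 3 | bridged bis[methyl (2E)-3-(trimethylstannyl)-5-(trimethylsilyl)pent-2-en-4-ynoate] | CCC[C@H](/C(C(=O)OC)=C(\[Sn](C)(C)C)C#C[Si](C)(C)C)O[Si](C(C)C)(C(C)C)O[Si](C(C)C)(C(C)C)O[C@H](CCC)/C(C(=O)OC)=C(\[Sn](C)(C)C)C#C[Si](C)(C)C
F4 | step 8 | mono-mesylate of diol 10 | CCC[C@@H](OS(C)(=O)=O)C1=C(Br)[C@@]2(OC1=O)[C@@H](Br)[C@H](Br)[C@@]21OC(=O)C([C@@H](CCC)O)=C1Br
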